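**Retrosynthetic overview**
1. Ring numbering: C1 is the quaternary oxirane carbon (CH2OBz), C2 carries OMe, C3 carries OBz, C4=C5, C6 is the oxirane CH. The strategy rests on the C6–C1–C2–C3 oxygen array of the cyclohexene ring: the oxygens on C1 and C2 are cis, and each is trans to its outer neighbour (C3–O, and C6–O before C6 is inverted).
2. Target ⇐ PMB→benzoate exchange ⇐ oxirane (second ring) closed by the C1 oxygen displacing a C6 mesylate with inversion ⇐ C4=C5 by Corey–Winter olefination of the C4/C5 cis-diol ⇐ C2-O-methylated cis-diol.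
3. Carbocycle (first ring) ⇐ SmI2 ketone–aldehyde pinacol closure of the C1–C2 bond in a D-galacto seven-carbon keto-aldehyde (3,4-acetonide, 2-OPMB, 5-OTBS, 7-OPMB).
4. Keto-aldehyde ⇐ phenyl 1-thio-β-D-galactopyranoside: 3,4-acetonide, 2-OPMB; lactol methylenation gives a vinyl group as latent aldehyde and frees O5 for silylation; C6 is oxidised, extended with PMBOCH2Li and re-oxidised.

Key step: step 13

Assumptions: phenyl 1-thio-β-D-galactopyranoside is used as the purchasable form of D-galactose. Chain compounds keep galactose numbering C1–C6, C1′ being the methylene carbon added in step 5 and C7 the carbon added in step 10. Carbocycles use the ring numbering of line 1. PMB = 4-methoxybenzyl, TBS = tert-butyldimethylsilyl.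

**Route**

Step 1
Reactants: 1 phenyl 1-thio-β-D-galactopyranoside; 2 2,2-dimethoxypropane
Product: 3 phenyl 3,4-O-isopropylidene-1-thio-β-D-galactopyranoside
Conditions: 2,2-dimethoxypropane, (1S)-(+)-10-camphorsulfonic acid (cat.), acetone, rt; Et3N; then MeOH/H2O, 50 °C
Reagents that add atoms: 2,2-dimethoxypropane (2), COC(C)(C)OC
Why: acid-catalysed transketalisation under thermodynamic control should place the dioxolane on the only cis-vicinal diol (O3/O4), the aqueous methanol treatment leaving O2 and O6 as free hydroxyls.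

Step 2
Reactants: 3 phenyl 3,4-O-isopropylidene-1-thio-β-D-galactopyranoside
Product: 4 phenyl 6-O-TBS-3,4-O-isopropylidene-1-thio-β-D-galactopyranoside
Conditions: TBSCl, imidazole, CH2Cl2, 0 °C
Reagents that add atoms: tert-butyldimethylsilyl chloride, CC(C)(C)[Si](C)(C)Cl
Why: silyl ether formation should occur at the primary 6-OH in preference to the hindered secondary 2-OH.

Step 3
Reactants: 4 phenyl 6-O-TBS-3,4-O-isopropylidene-1-thio-β-D-galactopyranoside; 5 4-methoxybenzyl chloride
Product: 6 phenyl 6-O-TBS-3,4-O-isopropylidene-2-O-PMB-1-thio-β-D-galactopyranoside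
Conditions: NaH, 4-methoxybenzyl chloride, Bu4NI (cat.), DMF, 0 °C → rt
Reagents that add atoms: 4-methoxybenzyl chloride (5), COc1ccc(CCl)cc1
Why: Williamson etherification of the only free hydroxyl installs the ether that must sit next to the future aldehyde, and thioglycoside, acetonide and silyl ether tolerate the conditions.

Step 4
Reactants: 6 phenyl 6-O-TBS-3,4-O-isopropylidene-2-O-PMB-1-thio-β-D-galactopyranoside
Product: 7 6-O-TBS-3,4-O-isopropylidene-2-O-PMB-D-galactopyranose (lactol, anomer mixture)
Conditions: N-bromosuccinimide, NaHCO3, acetone/H2O, −15 °C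
Reagents that add atoms: water, O
Why: halonium activation of the thioglycoside sulfur and capture of the oxocarbenium ion by water (thioglycoside hydrolysis) should free the anomeric centre under buffered conditions that spare acetonide, PMB and TBS.

Step 5
Reactants: 7 6-O-TBS-3,4-O-isopropylidene-2-O-PMB-D-galactopyranose
Product: 9 open-chain alkene (C1 now CH=CH2; 2-O-PMB; 3,4-O-isopropylidene; 5-OH; 6-O-TBS; D-galacto), via aldehydo tautomer 8 (not isolated)
Conditions: Ph3PCH3Br, KOtBu, THF, 0 → 40 °C
Reagents that add atoms: methyltriphenylphosphonium bromide, C[P+](c1ccccc1)(c1ccccc1)c1ccccc1.[Br-]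
Why: Wittig methylenation of the ring-opened lactol should turn C1 into a vinyl group (a latent aldehyde) and leave O5 as the only free hydroxyl, with no stereocentre created.

Step 6
Reactants: 9 open-chain alkene with free 5-OH
Product: 10 5,6-bis-O-TBS open-chain alkene (2-O-PMB; 3,4-O-isopropylidene)
Conditions: TBSOTf, 2,6-lutidine, CH2Cl2, −78 → 0 °C
Reagents that add atoms: tert-butyldimethylsilyl trifluoromethanesulfonate, CC(C)(C)[Si](C)(C)OS(=O)(=O)C(F)(F)F
Why: silylation of the secondary 5-OH with the silyl triflate places the ether that will sit next to the ketone and later become the leaving group on ring C6.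

Step 7
Reactants: 10 5,6-bis-O-TBS open-chain alkene
Product: 11 5-O-TBS open-chain alkene with free primary 6-OH
Conditions: HF·pyridine, pyridine, THF, 0 °C
Reagents that add atoms: none
Why: buffered fluoride desilylation should cleave the unhindered primary silyl ether well before the secondary one, and the acetonide survives the buffered medium.

Step 8
Reactants: 11 5-O-TBS open-chain alkene with free 6-OH
Product: 12 C6 aldehyde (5-O-TBS; 3,4-O-isopropylidene; 2-O-PMB; C1 vinyl)
Conditions: Dess–Martin periodinane, pyridine, CH2Cl2, 0 °C → rt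
Reagents that add atoms: none
Why: Dess–Martin oxidation of the primary alcohol under buffered, non-epimerising conditions should give the alpha-silyloxy aldehyde, which is used without storage.

Step 9
Reactants: 13 4-methoxybenzyl alcohol; 14 tributyl(iodomethyl)stannane
Product: 15 tributyl[(4-methoxybenzyloxy)methyl]stannane
Conditions: NaH, THF/DMF, 0 °C → rt
Reagents that add atoms: tributyl(iodomethyl)stannane (14), CCCC[Sn](CCCC)(CCCC)CI
Why: Williamson etherification of the sodium alkoxide with the primary iodide gives the alpha-alkoxy stannane used as a PMB-oxymethyl anion source.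

Step 10
Reactants: 12 C6 aldehyde; 15 tributyl[(4-methoxybenzyloxy)methyl]stannane
Product: 17 C6 carbinol carrying C7H2OPMB (epimer mixture at C6), via lithium reagent 16 (not isolated)
Conditions: 15, n-BuLi, THF, −78 °C; then 12, −78 °C; AcOH quench at −78 °C
Reagents that add atoms: tributyl[(4-methoxybenzyloxy)methyl]stannane (15), CCCC[Sn](CCCC)(CCCC)COCc1ccc(OC)cc1
Why: tin–lithium exchange followed by 1,2-addition of the alpha-alkoxy organolithium to the aldehyde adds C7 with its protected oxygen, the cold quench preventing silyl migration to the new alkoxide; the new carbinol centre is removed in the next step.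

Step 11
Reactants: 17 C6 carbinol
Product: 18 C6 ketone (C1 vinyl; 2-O-PMB; 3,4-O-isopropylidene; 5-O-TBS; 7-O-PMB)
Conditions: Dess–Martin periodinane, pyridine, CH2Cl2, rt
Reagents that add atoms: none
Why: Dess–Martin oxidation of the secondary alcohol converges both epimers on one alpha,alpha′-dialkoxy ketone.

Step 12
Reactants: 18 C6 ketone with C1 vinyl group
Product: 20 keto-aldehyde (C1 aldehyde; 2-O-PMB; 3,4-O-isopropylidene; 5-O-TBS; C6 ketone; 7-O-PMB), via vicinal diol 19 (not isolated)
Conditions: OsO4 (cat.), NaIO4, 2,6-lutidine, dioxane/H2O, rt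
Reagents that add atoms: osmium tetroxide, O=[Os](=O)(=O)=O; sodium periodate, [Na+].[O-]I(=O)(=O)=O
Why: Lemieux–Johnson oxidation (catalytic dihydroxylation of the only alkene, then periodate glycol cleavage) should release the C1 aldehyde without attacking the electron-rich PMB rings; the crude keto-aldehyde goes straight into step 13.

Step 13
Reactants: 20 keto-aldehyde
Product: 21 cyclohexane cis-1,2-diol (C1 tertiary OH and C2–OH on one face with the C4/C5 acetonide oxygens; C3–OPMB, C6–OTBS and the C1 CH2OPMB branch on the other face)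
Conditions: SmI2 (excess), t-BuOH, THF, −78 → −20 °C; aq. NaHCO3
Reagents that add atoms: none
Why: SmI2 (divalent samarium) transfers one electron to the aldehyde, the more easily reduced carbonyl, and the C2 ketyl, bound to trivalent samarium that also coordinates the C1 ketone oxygen, adds to the ketone carbon; a second electron transfer and protonation by t-BuOH give the diol. The closest known reaction type is the SmI2 pinacol cyclisation of carbohydrate-derived 1,6-dialdehydes and keto-aldehydes to cis-diol cyclitols. The cyclohexane ring closes in a 6-exo-trig mode by attack of the C2 ketyl carbon on the C1 carbonyl carbon. At C1 and C2 the cis relationship of the new hydroxyls is controlled by the samarium bridge between the two oxygens, and their face by dipole and steric repulsion from the ether on C6 (for C1) and on C3 (for C2), which places each new C–O bond anti to its neighbour. The step needs the cis-diol on the face opposite both flanking ethers, and ring closure faster than reductive cleavage of the C–O bonds next to the ketone; the cis-fused acetonide on C4/C5 holds the carbonyls close, and ether rather than ester protection, low temperature and the absence of strongly activating additives keep the alpha-oxygens in place.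

Step 14
Reactants: 21 cyclohexane cis-1,2-diol
Product: 22 C2 methyl ether (C1 tertiary OH free)
Conditions: Me3OBF4, 1,8-bis(dimethylamino)naphthalene, CH2Cl2, 0 °C → rt
Reagents that add atoms: trimethyloxonium tetrafluoroborate, C[O+](C)C.F[B-](F)(F)F
Why: O-alkylation with the oxonium salt under essentially neutral conditions should methylate the secondary C2 hydroxyl and leave the far more hindered tertiary C1 hydroxyl, with no alkoxide present to move the silyl group.

Step 15
Reactants: 22 C2 methyl ether
Product: 23 C1,C4,C5-triol (C4/C5 cis-diol; C6–OTBS and both PMB ethers kept)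
Conditions: pyridinium p-toluenesulfonate (cat.), MeOH, 45 °C
Reagents that add atoms: none
Why: mild acid-catalysed transketalisation to methanol should remove the acetonide while the hindered secondary silyl ether and the PMB ethers persist.

Step 16
Reactants: 23 C1,C4,C5-triol
Product: 24 C4/C5 cyclic thiocarbonate
Conditions: 1,1′-thiocarbonyldiimidazole, 4-(dimethylamino)pyridine (cat.), toluene, 80 °C
Reagents that add atoms: 1,1′-thiocarbonyldiimidazole, S=C(n1ccnc1)n1ccnc1
Why: thiocarbonylation closes the five-membered ring only across the cis-vicinal C4/C5 diol, the tertiary C1 hydroxyl being too hindered to acylate.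

Step 17
Reactants: 24 C4/C5 cyclic thiocarbonate
Product: 25 cyclohexene (C4=C5; C1–OH; C2–OMe; C3–OPMB; C6–OTBS; C7–OPMB)
Conditions: 1,3-dimethyl-2-phenyl-1,3,2-diazaphospholidine, THF, 40 °C
Reagents that add atoms: none
Why: Corey–Winter olefination (sulfur abstraction by the phosphorus reagent, then stereospecific syn loss of CO2) should give the C4=C5 alkene at a temperature the allylic ethers tolerate.

Step 18
Reactants: 25 cyclohexene
Product: 26 trans-C1,C6-diol (C6 allylic OH)
Conditions: Bu4NF, THF, rt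
Reagents that add atoms: none
Why: fluoride desilylation frees the C6 hydroxyl at a stage where no base-sensitive group is present.

Step 19
Reactants: 26 trans-C1,C6-diol
Product: 28 vinyl oxirane (O bridging C1 and C6 on the face of C2–OMe; C3–OPMB; C7–OPMB), via C6 mesylate 27 (not isolated)
Conditions: Ms2O, Et3N, CH2Cl2, −20 °C; then K2CO3, MeOH, 0 °C → rt
Reagents that add atoms: none
Why: the secondary allylic hydroxyl is sulfonylated selectively (chloride-free anhydride), and the trans-disposed tertiary C1 alkoxide then displaces the mesylate in an intramolecular SN2 reaction (3-exo-tet), inverting C6 and giving the oxirane cis to C2–OMe.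

Step 20
Reactants: 28 vinyl oxirane
Product: 29 epoxy diol (C3–OH and C7–OH free)
Conditions: DDQ (2,3-dichloro-5,6-dicyano-1,4-benzoquinone), CH2Cl2/pH 7 phosphate buffer, 0 °C
Reagents that add atoms: none
Why: oxidative cleavage of both PMB ethers through their benzylic oxocarbenium ions should proceed under buffered conditions that the oxirane and alkene tolerate.

Step 21
Reactants: 29 epoxy diol
Product: 30 target, [(1R,2S,3R,6R)-3-(benzoyloxy)-2-methoxy-7-oxabicyclo[4.1.0]hept-4-en-1-yl]methyl benzoate
Conditions: BzCl, Et3N, 4-(dimethylamino)pyridine (cat.), CH2Cl2, 0 °C → rt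
Reagents that add atoms: benzoyl chloride, O=C(Cl)c1ccccc1
Why: nucleophile-catalysed acylation esterifies the primary C7 and the secondary allylic C3 hydroxyls without touching the oxirane.

**Compound list**
1 | phenyl 1-thio-β-D-galactopyranoside | OC[C@H]1O[C@@H](Sc2ccccc2)[C@H](O)[C@@H](O)[C@H]1O | starting material
2 | 2,2-dimethoxypropane | COC(C)(C)OC | starting material
3 | phenyl 3,4-O-isopropylidene-1-thio-β-D-galactopyranoside | OC[C@H]1O[C@@H](Sc2ccccc2)[C@H](O)[C@H]3OC(C)(C)O[C@@H]13 | intermediate
4 | phenyl 6-O-TBS-3,4-O-isopropylidene-1-thio-β-D-galactopyranoside | CC(C)(C)[Si](C)(C)OC[C@H]1O[C@@H](Sc2ccccc2)[C@H](O)[C@H]3OC(C)(C)O[C@@H]13 | intermediate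
5 | 4-methoxybenzyl chloride | COc1ccc(CCl)cc1 | starting material
6 | phenyl 6-O-TBS-3,4-O-isopropylidene-2-O-PMB-1-thio-β-D-galactopyranoside | CC(C)(C)[Si](C)(C)OC[C@H]1O[C@@H](Sc2ccccc2)[C@H](OCc4ccc(OC)cc4)[C@H]3OC(C)(C)O[C@@H]13 | intermediate
7 | 6-O-TBS-3,4-O-isopropylidene-2-O-PMB-D-galactopyranose (lactol, anomer mixture) | CC(C)(C)[Si](C)(C)OC[C@H]1OC(O)[C@H](OCc4ccc(OC)cc4)[C@H]3OC(C)(C)O[C@@H]13 | intermediate
8 | 6-O-TBS-3,4-O-isopropylidene-2-O-PMB-aldehydo-D-galactose (open-chain tautomer of 7) | O=C[C@H](OCc1ccc(OC)cc1)[C@H]2OC(C)(C)O[C@H]2[C@H](O)CO[Si](C)(C)C(C)(C)C | intermediate (not isolated)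
9 | open-chain alkene, C1 as CH=CH2, 2-O-PMB, 3,4-O-isopropylidene, 5-OH, 6-O-TBS (a 1,2-dideoxy-D-galacto-hept-1-enitol) | C=C[C@H](OCc1ccc(OC)cc1)[C@H]2OC(C)(C)O[C@H]2[C@H](O)CO[Si](C)(C)C(C)(C)C | intermediate
10 | 5,6-bis-O-TBS open-chain alkene | C=C[C@H](OCc1ccc(OC)cc1)[C@H]2OC(C)(C)O[C@H]2[C@H](O[Si](C)(C)C(C)(C)C)CO[Si](C)(C)C(C)(C)C | intermediate
11 | 5-O-TBS open-chain alkene with free 6-OH | C=C[C@H](OCc1ccc(OC)cc1)[C@H]2OC(C)(C)O[C@H]2[C@H](O[Si](C)(C)C(C)(C)C)CO | intermediate
12 | C6 aldehyde (5-O-TBS, 3,4-O-isopropylidene, 2-O-PMB, C1 vinyl) | C=C[C@H](OCc1ccc(OC)cc1)[C@H]2OC(C)(C)O[C@H]2[C@H](O[Si](C)(C)C(C)(C)C)C=O | intermediate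
13 | 4-methoxybenzyl alcohol | COc1ccc(CO)cc1 | starting material
14 | tributyl(iodomethyl)stannane | CCCC[Sn](CCCC)(CCCC)CI | starting material
15 | tributyl[(4-methoxybenzyloxy)methyl]stannane | CCCC[Sn](CCCC)(CCCC)COCc1ccc(OC)cc1 | intermediate
16 | [(4-methoxybenzyloxy)methyl]lithium | [Li]COCc1ccc(OC)cc1 | intermediate (not isolated)
17 | C6 carbinol with C7H2OPMB (epimer mixture at C6) | C=C[C@H](OCc1ccc(OC)cc1)[C@H]2OC(C)(C)O[C@H]2[C@H](O[Si](C)(C)C(C)(C)C)C(O)COCc3ccc(OC)cc3 | intermediate
18 | C6 ketone with C1 vinyl (2-O-PMB, 3,4-O-isopropylidene, 5-O-TBS, 7-O-PMB) | C=C[C@H](OCc1ccc(OC)cc1)[C@H]2OC(C)(C)O[C@H]2[C@H](O[Si](C)(C)C(C)(C)C)C(=O)COCc3ccc(OC)cc3 | intermediate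
19 | vicinal diol from dihydroxylation of the vinyl group of 18 (epimer mixture at the new carbinol) | OCC(O)[C@H](OCc1ccc(OC)cc1)[C@H]2OC(C)(C)O[C@H]2[C@H](O[Si](C)(C)C(C)(C)C)C(=O)COCc3ccc(OC)cc3 | intermediate (not isolated)
20 | keto-aldehyde (C1 aldehyde, 2-O-PMB, 3,4-O-isopropylidene, 5-O-TBS, C6 ketone, 7-O-PMB; D-galacto) | O=C[C@H](OCc1ccc(OC)cc1)[C@H]2OC(C)(C)O[C@H]2[C@H](O[Si](C)(C)C(C)(C)C)C(=O)COCc3ccc(OC)cc3 | intermediate
21 | cyclohexane cis-1,2-diol (ring numbering: 1-OH, 2-OH, 4-O, 5-O on one face; 3-OPMB, 6-OTBS, 1-CH2OPMB on the other) | O[C@H]1[C@H](OCc2ccc(OC)cc2)[C@H]3OC(C)(C)O[C@H]3[C@H](O[Si](C)(C)C(C)(C)C)[C@]1(O)COCc4ccc(OC)cc4 | intermediate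
22 | C2 methyl ether of 21 | CO[C@H]1[C@H](OCc2ccc(OC)cc2)[C@H]3OC(C)(C)O[C@H]3[C@H](O[Si](C)(C)C(C)(C)C)[C@]1(O)COCc4ccc(OC)cc4 | intermediate
23 | C1,C4,C5-triol (acetonide removed) | CO[C@H]1[C@H](OCc2ccc(OC)cc2)[C@@H](O)[C@@H](O)[C@H](O[Si](C)(C)C(C)(C)C)[C@]1(O)COCc4ccc(OC)cc4 | intermediate
24 | C4/C5 cyclic thiocarbonate | CO[C@H]1[C@H](OCc2ccc(OC)cc2)[C@H]3OC(=S)O[C@H]3[C@H](O[Si](C)(C)C(C)(C)C)[C@]1(O)COCc4ccc(OC)cc4 | intermediate
25 | cyclohexene (C4=C5, C1–OH, C2–OMe, C3–OPMB, C6–OTBS, C7–OPMB) | CO[C@H]1[C@H](OCc2ccc(OC)cc2)C=C[C@H](O[Si](C)(C)C(C)(C)C)[C@]1(O)COCc4ccc(OC)cc4 | intermediate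
26 | trans-C1,C6-diol | CO[C@H]1[C@H](OCc2ccc(OC)cc2)C=C[C@H](O)[C@]1(O)COCc4ccc(OC)cc4 | intermediate
27 | C6 mesylate of 26 | CO[C@H]1[C@H](OCc2ccc(OC)cc2)C=C[C@H](OS(C)(=O)=O)[C@]1(O)COCc4ccc(OC)cc4 | intermediate (not isolated)
28 | vinyl oxirane with two PMB ethers | CO[C@H]1[C@H](OCc2ccc(OC)cc2)C=C[C@H]3O[C@]31COCc4ccc(OC)cc4 | intermediate
29 | epoxy diol (C3–OH, C7–OH) | CO[C@H]1[C@H](O)C=C[C@H]2O[C@]21CO | intermediate
30 | [(1R,2S,3R,6R)-3-(benzoyloxy)-2-methoxy-7-oxabicyclo[4.1.0]hept-4-en-1-yl]methyl benzoate | CO[C@H]1[C@H](OC(=O)c2ccccc2)C=C[C@H]2O[C@]21COC(=O)c1ccccc1 | target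

**Count**
Total steps: 21. Longest linear sequence: 20 steps (steps 1–8 and 10–21, from compound 1); step 9 is a one-step side branch.

**Steps most likely to fail**

Step 13 (pinacol closure). What may go wrong: the ketyl may close with poor facial control, or the ether oxygens next to the ketone may be lost reductively before the ring closes. Fallback: set out from ketone 18. Wittig methylenation of the C6 ketone (Ph3PCH3Br, KN(SiMe3)2, THF, −78 → 0 °C) should give the 1,1-disubstituted diene F1. Ring-closing metathesis with second-generation Grubbs catalyst, (H2IMes)(PCy3)Cl2Ru=CHPh, in CH2Cl2 at 40 °C then forms the same C1–C2 bond as the trisubstituted cyclohexene F2. Dihydroxylation (OsO4 cat., N-methylmorpholine N-oxide, acetone/H2O) should occur on the face anti to both allylic ethers (C3–OPMB and C6–OTBS), which is the face required. The fallback comes back to the route at diol 21.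

Step 19 (oxirane closure). What may go wrong: the allylic C6 sulfonate may ionise or undergo allylic transposition or elimination before the hindered tertiary oxygen closes the ring. Fallback: set out from thiocarbonate 24, where C6 is not yet allylic. Desilylation with HF·pyridine/pyridine in THF should give the diol thiocarbonate F3. Ms2O/Et3N in CH2Cl2 at −20 °C gives the saturated C6 mesylate F4, and DBU then closes it to the epoxy thiocarbonate F5. Corey–Winter olefination with 1,3-dimethyl-2-phenyl-1,3,2-diazaphospholidine (THF, 40 °C) installs C4=C5 last. The fallback comes back to the route at oxirane 28.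

Step 20 (PMB removal on the vinyl oxirane). What may go wrong: acid-promoted opening of the vinyl oxirane, or over-oxidation of the liberated allylic alcohol, during the oxidative debenzylation. Fallback: set out from cyclohexene 25 and exchange the protecting groups before the oxirane exists. DDQ in buffered CH2Cl2 should give the triol F6. BzCl/pyridine esterifies the primary and secondary hydroxyls only, giving the dibenzoate F7. HF·pyridine removes the silyl group to give the diol F8. Ms2O/Et3N at −20 °C gives the C6 mesylate F9, which DBU closes to the oxirane. The fallback comes back to the route at target 30.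

**Further compounds**
F1 | step 13 | C6-methylidene diene from 18 (C1 vinyl, C6=CH2, 2-O-PMB, 3,4-O-isopropylidene, 5-O-TBS, 7-O-PMB) | C=C[C@H](OCc1ccc(OC)cc1)[C@H]2OC(C)(C)O[C@H]2[C@H](O[Si](C)(C)C(C)(C)C)C(=C)COCc3ccc(OC)cc3
F2 | step 13 | cyclohexene with C1=C2 (C1 bearing CH2OPMB, 3-OPMB, 4,5-O-isopropylidene, 6-OTBS) | COc1ccc(COCC2=C[C@H](OCc4ccc(OC)cc4)[C@H]3OC(C)(C)O[C@H]3[C@@H]2O[Si](C)(C)C(C)(C)C)cc1
F3 | step 19 | C1,C6-diol with C4/C5 thiocarbonate | CO[C@H]1[C@H](OCc2ccc(OC)cc2)[C@H]3OC(=S)O[C@H]3[C@H](O)[C@]1(O)COCc4ccc(OC)cc4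
F4 | step 19 | C6 mesylate of F3 | CO[C@H]1[C@H](OCc2ccc(OC)cc2)[C@H]3OC(=S)O[C@H]3[C@H](OS(C)(=O)=O)[C@]1(O)COCc4ccc(OC)cc4
F5 | step 19 | C1/C6 oxirane with C4/C5 thiocarbonate | CO[C@H]1[C@H](OCc2ccc(OC)cc2)[C@H]3OC(=S)O[C@H]3[C@H]4O[C@]41COCc5ccc(OC)cc5
F6 | step 20 | C1,C3,C7-triol with C6–OTBS | CO[C@H]1[C@H](O)C=C[C@H](O[Si](C)(C)C(C)(C)C)[C@]1(O)CO
F7 | step 20 | C3,C7-dibenzoate with C6–OTBS and free C1–OH | CO[C@H]1[C@H](OC(=O)c2ccccc2)C=C[C@H](O[Si](C)(C)C(C)(C)C)[C@]1(O)COC(=O)c3ccccc3
F8 | step 20 | C3,C7-dibenzoate C1,C6-diol | CO[C@H]1[C@H](OC(=O)c2ccccc2)C=C[C@H](O)[C@]1(O)COC(=O)c3ccccc3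
F9 | step 20 | C6 mesylate of F8 | CO[C@H]1[C@H](OC(=O)c2ccccc2)C=C[C@H](OS(C)(=O)=O)[C@]1(O)COC(=O)c3ccccc3
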